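## Structural features

The target is a germacranolide of the heliangolide type: a ten-membered carbocycle (C1–C10) fused trans across C6–C7 to an α-methylene-γ-butyrolactone (O–C6, C7, C11=C13, C12=O). The carbocycle carries a trans 1,10-epoxide with methyl C14 on C10, a Z-trisubstituted alkene C4=C5 with hydroxymethyl C15 on C4, a secondary allylic alcohol at C3 and an angelate at C8. Six stereocentres are present: the contiguous triad C6 (R), C7 (R), C8 (R) with H-6 and H-7 anti and O-8 on the face opposite to H-7; the epoxide pair C1 (R)/C10 (R); and the carbinol C3 (S), two carbons from C1. Fragile groups are the methylene lactone (Michael acceptor), the angelate (Z to E isomerisation on acyl activation), the trisubstituted epoxide (acid, and the C3 hydroxyl three atoms away) and the two allylic alcohols. The real difficulty is the strained ten-membered ring that holds both a trans epoxide and a Z alkene, together with the C8 configuration, which is opposite to what a closed allylation transition state is expected to deliver. The key step exploits the unit C14–C10(=C1)–C2–C3(OH): an E-trisubstituted alkene (the later epoxide) with a homoallylic carbinol is what methylalumination of a terminal alkyne followed by epoxide opening produces, and it lets C3 come from the chiral pool.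

## Logic of the disconnections

**36 from 35.** The O–Si bonds at O3 and O15 are cut first. Free hydroxyls there would steer oxidants to C4=C5, could attack the epoxide and would complicate metathesis, so they stay masked to the end. The skeleton is not simplified, but every earlier step becomes chemoselective. The forward step needs a fluoride source that spares the epoxide, the Z-enoate and the methylene lactone.

**35 from 34.** The C4=C5 bond is cut. It is the only ring bond that can be made from two terminal alkenes without touching a stereocentre. The ring disappears and an open chain with all six stereocentres remains. The forward closure onto a 1,1-disubstituted alkene must beat dimerisation and give the Z alkene. C1–C10 must already be the epoxide, because a trisubstituted C1=C10 alkene would let the C5 carbene close a six-membered ring onto C10.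

**34 from 32 and 33.** The C8–O(alkyl) bond is cut, with inversion. The allylation that makes C7–C8 is expected to give 8S, the opposite of 36; displacement at C8 by the carboxylate of 33 corrects this and installs the ester in one step. 33 is never activated at its carbonyl, so its Z geometry is safe. The forward step needs a clean SN2 reaction at a secondary carbon next to the branched C7.

**32 from 20 and 30.** The C7–C8 bond is cut. C8 is a carbinol beside the lactone β-carbon, the retron of an aldehyde allylation by a 3-(halomethyl)butenolide; the alkene moves to C11=C13 as the bond forms, so the methylene lactone costs no extra step. Two fragments of similar size result. The forward step must attack anti to the C6 substituent, give one configuration at C8, and spare the β,γ-epoxy aldehyde.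

**30 from 29, 28 and 26.** The cuts are C13–Br (back to the silyl ether of 29), C12–O and C11–C12 (carbonylation of 28), and C11–I and C7–H (from the alkyne of 26). A hydroxyl-directed trans-hydrometalation places the metal on C11 cis to the carbinol, so CO insertion closes the butenolide with the C13 oxygen already in place. The lactone is reduced to an enynol with one stereocentre. The forward steps need regiocontrol by the C6 alkoxide and no racemisation at the doubly allylic C6.

**26 from 25, and 25 from 21 and 22.** The C6–C7 bond is cut (acetylide plus enal); the stereocentre is selected by enzymatic resolution of 25. Two commercial three-carbon pieces remain. The forward steps need 1,2-addition and an enzyme that tells vinyl from the alkynyl rod.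

**20 from 19, 18 and 17.** C8=O is traced back to the benzylic ether (19, then 18), and the epoxide C–O bonds to the E alkene of 17. The epoxide is set by reagent control on the open chain, before any base-sensitive lactone is present. The oxidant must pick the trisubstituted alkene and the correct face, and the O8 ether must come off without acid.

**17 from 16, 15, 14, 13 and 12.** C4=CH2 is traced to the ketone (16), the ketone to the carbinol (15), then the O15–Si bond (14), the acetal (13) and the O3–Si bond (12) are removed. C4 must end as sp2 carbon but had to be sp3 in 12, so that the oxirane used for C1–C2 was not allylic. The forward steps need three hydroxyls told apart and no epimerisation of C3 beside the ketone.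

**12 from 2, 9 and 8.** The C10–C14 and C1–C2 bonds are cut. Seven ring carbons (C8 to C4) and both C14 and C15 come from a four-carbon alkyne, a methyl source and a four-carbon oxirane. The forward step needs syn, regioselective methylmetalation, transfer of the alkenyl group and attack at the terminal oxirane carbon.

**8 from 7, 6, 5 and 3; 2 from 1.** The oxirane C–O bond (7), the sulfonate (6), the C1 oxidation level (5) and the enediol C–C bond of 3 are traced back in turn. Both stereocentres of 8 are C4 and C5 of 3, with the terminal acetal already in place, so no acetal migration or inversion is needed. 2 is the benzylic ether of 1, chosen because it survives the acetal hydrolysis and is later removed without acid or fluoride.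

## Other disconnections considered

**Alternative 1:** The lactone C6–O bond is cut after the epoxide oxygen has been taken off. The precursors are the desepoxy lactone A2 and, before it, the ring acid A1 (ten-membered ring intact, C12 as CO2H, C6 as CH2).
- Forward key step: a cytochrome P450 monooxygenase of the class that hydroxylates C6 of germacrene-type C12 acids would abstract the C6 α-hydrogen of A1, return hydroxyl by rebound, and the 6α-alcohol would close on C12 to give A2 with the trans lactone. Epoxidation of C1=C10 would finish.
- In favour: one protecting-group-free C–H oxidation sets C6 and the lactone with enzyme-level control. The Michael-acceptor lactone appears only two steps from the end, which is better than the chosen plan, where it is carried through four steps.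
- Against: A1 already holds the ring, the Z alkene, C3, C7, C8 and the angelate, so the hard part is only moved. Enzymes of this class are known for the unoxidised 4E hydrocarbon acid, so a 4Z, C3/C15-hydroxylated, C8-acylated substrate would need an engineered enzyme. The closing epoxidation would face two free allylic hydroxyls that direct peracids to C4=C5.
- Comparison: structurally the chosen plan brings O6 in with a resolved butenolide. Mechanistically radical rebound in a pocket replaces a polar allylation and would equal it in C6 control if a fitting enzyme exists. The final stage is shorter, but a chemical route to A1 is expected to cost at least as many steps as the whole chosen route.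

**Alternative 2:** The C1=C10 alkene and the C6 carbonyl of dienone A4 are traced to a C6–C10 bond. The ten-membered ring is then hidden in the cis-fused five–seven bicyclic carbinol mesylate A3 (tertiary C6 alcohol at the ring fusion, mesylate on C1, methyl on C10).
- Forward key step: potassium tert-butoxide would form the C6 alkoxide of A3, and the C6–C10 bond would break antiperiplanar to the C1–O bond in a Grob fragmentation. This gives the C6 ketone and the E alkene of A4.
- In favour: the medium ring is released from a bicycle and never closed against entropy, and the E geometry follows stereospecifically from C1/C10. On ring formation this alternative is safer than a ten-membered ring-closing metathesis.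
- Against: three stereocentres (C1, C6, C10) are built only to be destroyed. After A4 a long tail remains: face-selective reduction of a flexible cyclodecadienone at C6, oxidation of the C12 acetal and lactonisation, methylenation at C11, exchange of the C8 ether for the angelate, substrate-controlled epoxidation and desilylation.
- Comparison: both plans end with the same oxygen pattern, but here C3, C7 and C8 must be set on the bicycle by separate operations. The fragmentation is stereospecific where metathesis is under conformational control, a point for the alternative. The linear build of A3 plus about eight steps after A4 is expected to be longer than the convergent chosen route.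

**Alternative 3:** The C7–C8 and C11–C13 bonds are cut around the lactone. The components are dithiane A5 (C8 as masked acyl carbon with C9–C3 attached), the (S)-5-(silyloxymethyl)butenolide A6 and the methyleneiminium salt A7.
- Forward key step: the 2-lithio derivative of A5 would add to C7 of A6 on the face opposite the C6 substituent, and the lactone enolate would be trapped at C11 by A7. This gives the trans Mannich base A8 in one flask.
- In favour: two C–C bonds and the C6/C7 trans relationship arise in one operation. The future methylene group is stored as an amine until the end; in masking the Michael acceptor this plan is better than the chosen one. In C6/C7 control it is equal, since both rely on the facial bias of a 5-substituted butenolide.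
- Against: C8 arrives at the ketone level behind a hindered, fully substituted dithiane, so unmasking and a stereoselective reduction to the 8β alcohol are needed. C3 is an achiral CH2O group and C4, C5 and C15 are absent. The C3 stereocentre, the Z alkene and the ring therefore remain to be made, probably by a macrocyclising carbonyl addition of uncertain selectivity.
- Comparison: the chosen plan fixes C3 from the chiral pool in its key step and needs no redox adjustment at C8. The conjugate addition–Mannich cascade is as dependable as the zinc allylation. The cascade is shorter at the lactone, but the missing C3–C5/C15 sector and the ring closure make the total no shorter.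

Key step: step 6

Assumption: 3, 21 and the D-fructose-derived epoxidation ketone are taken as purchasable (3 is otherwise one acetalisation from L-ascorbic acid).
Assumption: the zinc allylation of step 20 is taken to pass through a closed chair arrangement and give the 8S alcohol, so the ester is introduced with inversion; the other outcome is covered at the end.
Assumption: the lipase of step 16 is taken to follow the usual size rule for secondary alcohols (vinyl small, alkynyl chain large).

## Route

Step 1
Reactants: 1 but-3-yn-1-ol
Product: 2 1-[(but-3-yn-1-yloxy)methyl]-4-methoxybenzene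
Conditions: NaH, 4-methoxybenzyl chloride, Bu4NI (cat.), THF/DMF, 0 °C → rt
Reagents that add atoms: 4-methoxybenzyl chloride, COc1ccc(CCl)cc1
Why: Williamson etherification of the primary alkoxide; the p-methoxybenzyl ether tolerates the alane, butyllithium and aqueous acetic acid and is later removed oxidatively beside silyl ethers and the epoxide.

Step 2
Reactants: 3 5,6-O-isopropylidene-L-ascorbic acid
Product: 5 ethyl 3,4-O-isopropylidene-L-threonate, via potassium threonate acetonide 4 (not isolated)
Conditions: 30% H2O2, K2CO3, H2O, 0 °C → rt; evaporation; EtI, MeCN, reflux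
Reagents that add atoms: hydrogen peroxide, OO; iodoethane, CCI
Why: Alkaline peroxide cleaves the enediol C2–C3 bond, excising C1/C2 as oxalate and leaving C4 and C5 of 3 untouched as the (2R,3S)-threonate; alkylation of the carboxylate gives the ester.

Step 3
Reactants: 5 ethyl 3,4-O-isopropylidene-L-threonate
Product: 6 (1S)-1-[(4S)-2,2-dimethyl-1,3-dioxolan-4-yl]ethane-1,2-diol
Conditions: LiAlH4, THF, 0 °C → rt
Reagents that add atoms: none
Why: Hydride reduction of the ester to the primary alcohol; the acetal is inert and no bond to either stereocentre is touched, so the L-threo diol results.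

Step 4
Reactants: 6 (1S)-1-[(4S)-2,2-dimethyl-1,3-dioxolan-4-yl]ethane-1,2-diol
Product: 7 (2S)-2-[(4S)-2,2-dimethyl-1,3-dioxolan-4-yl]-2-hydroxyethyl 4-methylbenzenesulfonate
Conditions: 4-toluenesulfonyl chloride, Et3N, Bu2SnO (2 mol %), CH2Cl2, 0 °C → rt
Reagents that add atoms: 4-toluenesulfonyl chloride, Cc1ccc(cc1)S(Cl)(=O)=O
Why: The stannylene acetal formed catalytically from the 1,2-diol activates the primary oxygen, so sulfonylation should occur only there (selective primary tosylation of a terminal diol).

Step 5
Reactants: 7 (2S)-2-[(4S)-2,2-dimethyl-1,3-dioxolan-4-yl]-2-hydroxyethyl 4-methylbenzenesulfonate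
Product: 8 (4S)-2,2-dimethyl-4-[(2S)-oxiran-2-yl]-1,3-dioxolane
Conditions: K2CO3, MeOH, 0 °C → rt
Reagents that add atoms: none
Why: Intramolecular Williamson closure by the secondary alkoxide on the primary sulfonate; the C–O bond of the stereocentre is not broken, so the oxirane carbon stays S.

Step 6
Reactants: 2 1-[(but-3-yn-1-yloxy)methyl]-4-methoxybenzene; 9 trimethylaluminium; 8 (4S)-2,2-dimethyl-4-[(2S)-oxiran-2-yl]-1,3-dioxolane
Product: 12 (1S,3E)-1-[(4S)-2,2-dimethyl-1,3-dioxolan-4-yl]-6-[(4-methoxybenzyl)oxy]-4-methylhex-3-en-1-ol, via alkenyldimethylalane 10 (not isolated), via lithium alkenylalanate 11 (not isolated)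
Conditions: 9 (2.5 equiv), Cp2ZrCl2 (0.25 equiv), CH2Cl2, 0 °C → rt; volatiles removed in vacuo; hexane, n-BuLi, −78 → 0 °C; 8, THF, −78 °C → rt; aq. KNaC4H4O6
Reagents that add atoms: trimethylaluminium (compound 9), C[Al](C)C
Why: Cp2ZrCl2 and AlMe3 form a methylzirconocene–aluminate pair that adds methyl and metal syn across the terminal alkyne of 2, methyl to the internal carbon (C10) and metal to the terminal carbon (C1); transmetalation gives the (E)-alkenylalane 10 and returns the zirconium catalyst (Negishi zirconium-catalysed carboalumination). Butyllithium turns the Lewis-acidic, weakly nucleophilic alane into the alanate 11, in which the sp2 ligand is the one most readily transferred. The alanate opens 8 by SN2 attack at the unsubstituted oxirane carbon (C2) with retention of alkene geometry, forming C1–C2 and freeing the C3 alkoxide; the closest known reaction type is the opening of terminal epoxides by alkenylalanates after methylalumination. No ring is closed and no stereocentre is created: C3 keeps the S configuration of 8 because its C–O bond is not broken, and C4 is untouched. The step needs regioselective methylmetalation (secured by the terminal alkyne and by keeping the homopropargylic ether at or below room temperature so that chelation does not scramble geometry) and E geometry (secured by syn addition). It also needs alkenyl rather than methyl or butyl transfer (helped by removing excess AlMe3 before ate formation) and terminal attack on the oxirane (steric; the oxirane is not allylic, so no SN2′ path exists). The ate complex is not Lewis acidic, so the acetal and the benzylic ether should survive.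

Step 7
Reactants: 12 (1S,3E)-1-[(4S)-2,2-dimethyl-1,3-dioxolan-4-yl]-6-[(4-methoxybenzyl)oxy]-4-methylhex-3-en-1-ol
Product: 13 tert-butyl({(1S,3E)-1-[(4S)-2,2-dimethyl-1,3-dioxolan-4-yl]-6-[(4-methoxybenzyl)oxy]-4-methylhex-3-en-1-yl}oxy)dimethylsilane
Conditions: tert-butyldimethylsilyl chloride, imidazole, DMF, rt → 40 °C
Reagents that add atoms: tert-butyldimethylsilyl chloride, CC(C)(C)[Si](C)(C)Cl
Why: Silylation of the secondary C3 alcohol; this ether survives aqueous acetic acid, DDQ, ylide, zinc and ruthenium and is cleaved by fluoride at the end.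

Step 8
Reactants: 13 the C3 silyl ether of 12
Product: 14 (2S,3S,5E)-3-[(tert-butyldimethylsilyl)oxy]-8-[(4-methoxybenzyl)oxy]-6-methyloct-5-ene-1,2-diol
Conditions: AcOH/H2O/THF (3:1:1), 35 °C
Reagents that add atoms: none
Why: Mild acid hydrolysis of the terminal isopropylidene acetal; the secondary silyl ether, the benzylic ether and the alkene tolerate aqueous acetic acid, and no epoxide is present yet.

Step 9
Reactants: 14 (2S,3S,5E)-3-[(tert-butyldimethylsilyl)oxy]-8-[(4-methoxybenzyl)oxy]-6-methyloct-5-ene-1,2-diol
Product: 15 (2S,3S,5E)-1,3-bis[(tert-butyldimethylsilyl)oxy]-8-[(4-methoxybenzyl)oxy]-6-methyloct-5-en-2-ol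
Conditions: tert-butyldimethylsilyl chloride (1.05 equiv), imidazole, CH2Cl2, −10 → 0 °C
Reagents that add atoms: tert-butyldimethylsilyl chloride, CC(C)(C)[Si](C)(C)Cl
Why: Steric differentiation: the primary C15 hydroxyl is silylated far faster than the C4 hydroxyl flanked by two oxygenated carbons.

Step 10
Reactants: 15 (2S,3S,5E)-1,3-bis[(tert-butyldimethylsilyl)oxy]-8-[(4-methoxybenzyl)oxy]-6-methyloct-5-en-2-ol
Product: 16 (3S,5E)-1,3-bis[(tert-butyldimethylsilyl)oxy]-8-[(4-methoxybenzyl)oxy]-6-methyloct-5-en-2-one
Conditions: Dess–Martin periodinane, NaHCO3, CH2Cl2, 0 °C → rt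
Reagents that add atoms: none
Why: Dess–Martin oxidation under buffered, non-enolising conditions, so the adjacent C3 stereocentre is kept while the C4 stereocentre is deliberately erased.

Step 11
Reactants: 16 (3S,5E)-1,3-bis[(tert-butyldimethylsilyl)oxy]-8-[(4-methoxybenzyl)oxy]-6-methyloct-5-en-2-one
Product: 17 (3S,5E)-1,3-bis[(tert-butyldimethylsilyl)oxy]-8-[(4-methoxybenzyl)oxy]-6-methyl-2-methylideneoct-5-ene
Conditions: Ph3PCH3Br, KN(SiMe3)2, THF, 0 °C; then 16, −78 → 0 °C
Reagents that add atoms: methyltriphenylphosphonium bromide, C[P+](c1ccccc1)(c1ccccc1)c1ccccc1.[Br-]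
Why: Wittig methylenation with the non-stabilised ylide gives the 1,1-disubstituted alkene that becomes C4 of the ring alkene; low temperature and short contact limit enolisation towards C3.

Step 12
Reactants: 17 (3S,5E)-1,3-bis[(tert-butyldimethylsilyl)oxy]-8-[(4-methoxybenzyl)oxy]-6-methyl-2-methylideneoct-5-ene
Product: 18 (3S,5R,6R)-1,3-bis[(tert-butyldimethylsilyl)oxy]-5,6-epoxy-8-[(4-methoxybenzyl)oxy]-6-methyl-2-methylideneoctane
Conditions: Shi ketone from D-fructose (1,2:4,5-di-O-isopropylidene-β-D-erythro-hexo-2,3-diulo-2,6-pyranose, 0.3 equiv), KHSO5 (as 2KHSO5·KHSO4·K2SO4), K2CO3, Bu4NHSO4, MeCN/CH2(OMe)2/aq. Na2B4O7 buffer (pH 10.5), 0 °C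
Reagents that add atoms: potassium peroxymonosulfate, [K+].[O-]S(=O)(=O)OO
Why: Shi asymmetric epoxidation: the chiral dioxirane attacks the electron-rich E-trisubstituted alkene through a spiro transition state and, with the D-fructose-derived ketone, should deliver oxygen to the face that gives the (1R,10R) trans epoxide (reagent control; syn addition keeps C2 and C9 trans). The 1,1-disubstituted alkene between two silyloxy carbons is electron-poor and shielded and should not react.

Step 13
Reactants: 18 (3S,5R,6R)-1,3-bis[(tert-butyldimethylsilyl)oxy]-5,6-epoxy-8-[(4-methoxybenzyl)oxy]-6-methyl-2-methylideneoctane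
Product: 19 (3R,4R,6S)-6,8-bis[(tert-butyldimethylsilyl)oxy]-3,4-epoxy-3-methyl-7-methylideneoctan-1-ol
Conditions: DDQ, CH2Cl2/pH 7 phosphate buffer, 0 °C
Reagents that add atoms: none
Why: Oxidative cleavage of the p-methoxybenzyl ether by hydride abstraction; the buffered neutral medium spares the silyl ethers and the acid-sensitive epoxide.

Step 14
Reactants: 19 (3R,4R,6S)-6,8-bis[(tert-butyldimethylsilyl)oxy]-3,4-epoxy-3-methyl-7-methylideneoctan-1-ol
Product: 20 (3R,4R,6S)-6,8-bis[(tert-butyldimethylsilyl)oxy]-3,4-epoxy-3-methyl-7-methylideneoctanal
Conditions: Dess–Martin periodinane, NaHCO3, CH2Cl2, 0 °C; used crude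
Reagents that add atoms: none
Why: Buffered Dess–Martin oxidation to the C8 aldehyde; the β,γ-epoxy aldehyde is prone to base-induced epoxide opening, so it is not chromatographed and is used at once.

Step 15
Reactants: 21 tert-butyldimethyl(prop-2-yn-1-yloxy)silane; 22 acrolein
Product: 25 (±)-6-[(tert-butyldimethylsilyl)oxy]hex-1-en-4-yn-3-yl acetate, via lithium acetylide 23 (not isolated), via lithium alkoxide 24 (not isolated)
Conditions: n-BuLi, THF, −78 °C; 22; Ac2O, −78 °C → rt
Reagents that add atoms: acetic anhydride, CC(=O)OC(C)=O
Why: 1,2-Addition of the lithium acetylide to the enal forms C6–C7; trapping the alkoxide with acetic anhydride gives, in the same flask, the racemic ester needed for enzymatic resolution.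

Step 16
Reactants: 25 (±)-6-[(tert-butyldimethylsilyl)oxy]hex-1-en-4-yn-3-yl acetate
Product: 26 (3R)-6-[(tert-butyldimethylsilyl)oxy]hex-1-en-4-yn-3-ol
Conditions: immobilised Candida antarctica lipase B, pH 7 phosphate buffer/MTBE, 30 °C, stopped below half conversion
Reagents that add atoms: none
Why: Lipase-catalysed enantioselective hydrolysis (kinetic resolution): by the size rule for secondary alcohols the enzyme should accept the ester with vinyl in the small pocket and the silyloxymethyl-alkynyl rod in the large one, that is the (R)-acetate, and release 26 while the (S)-acetate stays. The stereocentre is selected, not formed.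

Step 17
Reactants: 26 (3R)-6-[(tert-butyldimethylsilyl)oxy]hex-1-en-4-yn-3-ol
Product: 28 (3R,4Z)-6-[(tert-butyldimethylsilyl)oxy]-5-iodohexa-1,4-dien-3-ol, via sodium oxa-aluminate 27 (not isolated)
Conditions: NaAlH2(OCH2CH2OMe)2, THF, 0 °C; EtOAc; I2, −78 → 0 °C
Reagents that add atoms: iodine, II
Why: Alkoxide-directed trans-hydroalumination: hydride is delivered to the near alkyne carbon (C7) and aluminium stays on C11 in a five-membered chelate. Iodinolysis with retention gives the Z iodoalkene with iodine cis to the carbinol carbon, as needed for lactonisation.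

Step 18
Reactants: 28 (3R,4Z)-6-[(tert-butyldimethylsilyl)oxy]-5-iodohexa-1,4-dien-3-ol
Product: 29 (5R)-3-{[(tert-butyldimethylsilyl)oxy]methyl}-5-ethenylfuran-2(5H)-one
Conditions: PdCl2(PPh3)2 (5 mol %), CO (1 atm), K2CO3, THF, 50 °C
Reagents that add atoms: carbon monoxide, [C-]#[O+]
Why: Palladium-catalysed carbonylative lactonisation: zerovalent palladium inserts into the C–I bond, CO inserts, and the cis hydroxyl captures the acylpalladium to close the butenolide; the C6 stereocentre takes no part.

Step 19
Reactants: 29 (5R)-3-{[(tert-butyldimethylsilyl)oxy]methyl}-5-ethenylfuran-2(5H)-one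
Product: 30 (5R)-3-(bromomethyl)-5-ethenylfuran-2(5H)-one
Conditions: Ph3PBr2, CH2Cl2, 0 °C → rt
Reagents that add atoms: dibromotriphenylphosphorane, BrP(Br)(c1ccccc1)(c1ccccc1)c1ccccc1
Why: Triphenylphosphine dibromide converts the primary allylic silyl ether directly into the bromide through the alkoxyphosphonium ion; the conjugated primary bromide is the favoured allylic isomer.

Step 20
Reactants: 20 (3R,4R,6S)-6,8-bis[(tert-butyldimethylsilyl)oxy]-3,4-epoxy-3-methyl-7-methylideneoctanal; 30 (5R)-3-(bromomethyl)-5-ethenylfuran-2(5H)-one
Product: 32 (4R,5R)-4-{(1S,3R,4R,6S)-6,8-bis[(tert-butyldimethylsilyl)oxy]-3,4-epoxy-1-hydroxy-3-methyl-7-methylideneoctyl}-5-ethenyl-3-methylideneoxolan-2-one, via allylzinc bromide 31 (not isolated)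
Conditions: Zn dust, THF/sat. aq. NH4Cl, 0 °C
Reagents that add atoms: none
Why: Barbier allylation: zinc inserts into the allylic C–Br bond and 31 adds through its γ-carbon (C7) to the aldehyde, moving the alkene to the exocyclic C11=C13 position. C7 is set by attack anti to the C6 vinyl group (trans lactone), and C8 by a chair Zimmerman–Traxler arrangement with the aldehyde chain equatorial, which places O8 anti to C6 (8S). In situ generation keeps the allylzinc from opening the lactone by elimination, and the near-neutral medium spares the epoxide.

Step 21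
Reactants: 32 the (6R,7R,8S) alcohol; 33 angelic acid [(2Z)-2-methylbut-2-enoic acid]
Product: 34 (1R,3R,4R,6S)-6,8-bis[(tert-butyldimethylsilyl)oxy]-1-[(2R,3R)-2-ethenyl-4-methylidene-5-oxooxolan-3-yl]-3,4-epoxy-3-methyl-7-methylideneoctyl (2Z)-2-methylbut-2-enoate
Conditions: PPh3, diisopropyl azodicarboxylate, 33, toluene, 0 °C → rt
Reagents that add atoms: angelic acid (compound 33), C/C=C(/C)C(=O)O
Why: Mitsunobu esterification: the C8 alcohol is activated as its alkoxyphosphonium ion and displaced by angelate with inversion, turning 8S into the required 8R ester. The acid acts as a carboxylate nucleophile and is never activated at its acyl carbon, which is the usual cause of Z to E isomerisation.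

Step 22
Reactants: 34 the (8R)-angelate diene
Product: 35 3,15-bis-O-(tert-butyldimethylsilyl) ether of the target [(1R,3S,4Z,6R,7R,8R,10R)-configured ten-membered lactone]
Conditions: second-generation Grubbs catalyst RuCl2(=CHPh)(PCy3)(H2IMes) (15 mol %, in portions), 1,4-benzoquinone (cat.), toluene, 0.001 M, 80 °C
Reagents that add atoms: none
Why: Ring-closing olefin metathesis: the carbene loads on the unhindered C5 vinyl group and closes onto the C4 methylene with loss of ethene, forming the ten-membered ring and the trisubstituted C4=C5 alkene. The Z isomer is expected as the less strained geometry in a ten-membered ring that already holds the trans lactone and trans epoxide. With the epoxide in place no second trisubstituted alkene can divert the carbene into a six-membered ring; the enoate and the methylene lactone are poor metathesis partners.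

Step 23
Reactants: 35 3,15-bis-O-(tert-butyldimethylsilyl) ether of the target
Product: 36 (1R,3S,4Z,6R,7R,8R,10R)-8-angeloyloxy-1,10-epoxy-3,15-dihydroxygermacra-4,11(13)-dien-12,6-olide (target, CNP0187917.1)
Conditions: HF·pyridine, pyridine, THF, 0 °C → rt
Reagents that add atoms: none
Why: Fluoride cleavage of both silyl ethers under buffered, weakly acidic conditions of the kind that trisubstituted epoxides, enoates and methylene lactones normally tolerate; no stereocentre is affected.

## Compound list

1 | but-3-yn-1-ol | C#CCCO | starting material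
2 | 1-[(but-3-yn-1-yloxy)methyl]-4-methoxybenzene | C#CCCOCc1ccc(OC)cc1 | intermediate
3 | 5,6-O-isopropylidene-L-ascorbic acid | CC1(C)OC[C@H](O1)[C@H]1OC(=O)C(O)=C1O | starting material
4 | potassium (2R)-2-[(4S)-2,2-dimethyl-1,3-dioxolan-4-yl]-2-hydroxyacetate | [K+].[O-]C(=O)[C@H](O)[C@@H]1COC(C)(C)O1 | intermediate (not isolated)
5 | ethyl (2R)-2-[(4S)-2,2-dimethyl-1,3-dioxolan-4-yl]-2-hydroxyacetate | CCOC(=O)[C@H](O)[C@@H]1COC(C)(C)O1 | intermediate
6 | (1S)-1-[(4S)-2,2-dimethyl-1,3-dioxolan-4-yl]ethane-1,2-diol | OC[C@H](O)[C@@H]1COC(C)(C)O1 | intermediate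
7 | (2S)-2-[(4S)-2,2-dimethyl-1,3-dioxolan-4-yl]-2-hydroxyethyl 4-methylbenzenesulfonate | Cc1ccc(cc1)S(=O)(=O)OC[C@H](O)[C@@H]1COC(C)(C)O1 | intermediate
8 | (4S)-2,2-dimethyl-4-[(2S)-oxiran-2-yl]-1,3-dioxolane | C1O[C@@H]1[C@@H]2COC(C)(C)O2 | intermediate
9 | trimethylaluminium | C[Al](C)C | starting material
10 | (E)-[4-(4-methoxybenzyloxy)-2-methylbut-1-en-1-yl]dimethylalane | COc1ccc(COCC/C(C)=C/[Al](C)C)cc1 | intermediate (not isolated)
11 | lithium butyl[(E)-4-(4-methoxybenzyloxy)-2-methylbut-1-en-1-yl]dimethylaluminate | [Li+].CCCC[Al-](C)(C)/C=C(\C)CCOCc1ccc(OC)cc1 | intermediate (not isolated)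
12 | (1S,3E)-1-[(4S)-2,2-dimethyl-1,3-dioxolan-4-yl]-6-[(4-methoxybenzyl)oxy]-4-methylhex-3-en-1-ol | COc1ccc(COCC/C(C)=C/C[C@H](O)[C@@H]2COC(C)(C)O2)cc1 | intermediate
13 | tert-butyl({(1S,3E)-1-[(4S)-2,2-dimethyl-1,3-dioxolan-4-yl]-6-[(4-methoxybenzyl)oxy]-4-methylhex-3-en-1-yl}oxy)dimethylsilane | COc1ccc(COCC/C(C)=C/C[C@H](O[Si](C)(C)C(C)(C)C)[C@@H]2COC(C)(C)O2)cc1 | intermediate
14 | (2S,3S,5E)-3-[(tert-butyldimethylsilyl)oxy]-8-[(4-methoxybenzyl)oxy]-6-methyloct-5-ene-1,2-diol | COc1ccc(COCC/C(C)=C/C[C@H](O[Si](C)(C)C(C)(C)C)[C@@H](O)CO)cc1 | intermediate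
15 | (2S,3S,5E)-1,3-bis[(tert-butyldimethylsilyl)oxy]-8-[(4-methoxybenzyl)oxy]-6-methyloct-5-en-2-ol | COc1ccc(COCC/C(C)=C/C[C@H](O[Si](C)(C)C(C)(C)C)[C@@H](O)CO[Si](C)(C)C(C)(C)C)cc1 | intermediate
16 | (3S,5E)-1,3-bis[(tert-butyldimethylsilyl)oxy]-8-[(4-methoxybenzyl)oxy]-6-methyloct-5-en-2-one | COc1ccc(COCC/C(C)=C/C[C@H](O[Si](C)(C)C(C)(C)C)C(=O)CO[Si](C)(C)C(C)(C)C)cc1 | intermediate
17 | (3S,5E)-1,3-bis[(tert-butyldimethylsilyl)oxy]-8-[(4-methoxybenzyl)oxy]-6-methyl-2-methylideneoct-5-ene | COc1ccc(COCC/C(C)=C/C[C@H](O[Si](C)(C)C(C)(C)C)C(=C)CO[Si](C)(C)C(C)(C)C)cc1 | intermediate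
18 | (3S,5R,6R)-1,3-bis[(tert-butyldimethylsilyl)oxy]-5,6-epoxy-8-[(4-methoxybenzyl)oxy]-6-methyl-2-methylideneoctane | COc1ccc(COCC[C@@]2(C)O[C@@H]2C[C@H](O[Si](C)(C)C(C)(C)C)C(=C)CO[Si](C)(C)C(C)(C)C)cc1 | intermediate
19 | (3R,4R,6S)-6,8-bis[(tert-butyldimethylsilyl)oxy]-3,4-epoxy-3-methyl-7-methylideneoctan-1-ol | OCC[C@@]1(C)O[C@@H]1C[C@H](O[Si](C)(C)C(C)(C)C)C(=C)CO[Si](C)(C)C(C)(C)C | intermediate
20 | (3R,4R,6S)-6,8-bis[(tert-butyldimethylsilyl)oxy]-3,4-epoxy-3-methyl-7-methylideneoctanal | O=CC[C@@]1(C)O[C@@H]1C[C@H](O[Si](C)(C)C(C)(C)C)C(=C)CO[Si](C)(C)C(C)(C)C | intermediate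
21 | tert-butyldimethyl(prop-2-yn-1-yloxy)silane | C#CCO[Si](C)(C)C(C)(C)C | starting material
22 | acrolein (prop-2-enal) | C=CC=O | starting material
23 | lithium 3-[(tert-butyldimethylsilyl)oxy]prop-1-yn-1-ide | [Li]C#CCO[Si](C)(C)C(C)(C)C | intermediate (not isolated)
24 | lithium (±)-6-[(tert-butyldimethylsilyl)oxy]hex-1-en-4-yn-3-olate | [Li]OC(C=C)C#CCO[Si](C)(C)C(C)(C)C | intermediate (not isolated)
25 | (±)-6-[(tert-butyldimethylsilyl)oxy]hex-1-en-4-yn-3-yl acetate (racemate) | CC(=O)OC(C=C)C#CCO[Si](C)(C)C(C)(C)C | intermediate
26 | (3R)-6-[(tert-butyldimethylsilyl)oxy]hex-1-en-4-yn-3-ol | C=C[C@@H](O)C#CCO[Si](C)(C)C(C)(C)C | intermediate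
27 | sodium bis(2-methoxyethoxy) oxa-aluminate chelate of the (Z)-alkenylalane (five-membered O–Al–C11=C7–C6 ring, C6 R) | [Na+].C=C[C@H]1O[Al-](OCCOC)(OCCOC)C(CO[Si](C)(C)C(C)(C)C)=C1 | intermediate (not isolated)
28 | (3R,4Z)-6-[(tert-butyldimethylsilyl)oxy]-5-iodohexa-1,4-dien-3-ol | C=C[C@@H](O)/C=C(\I)CO[Si](C)(C)C(C)(C)C | intermediate
29 | (5R)-3-{[(tert-butyldimethylsilyl)oxy]methyl}-5-ethenylfuran-2(5H)-one | C=C[C@H]1OC(=O)C(CO[Si](C)(C)C(C)(C)C)=C1 | intermediate
30 | (5R)-3-(bromomethyl)-5-ethenylfuran-2(5H)-one | C=C[C@H]1OC(=O)C(CBr)=C1 | intermediate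
31 | {[(5R)-5-ethenyl-2-oxo-2,5-dihydrofuran-3-yl]methyl}zinc bromide | C=C[C@H]1OC(=O)C(C[Zn]Br)=C1 | intermediate (not isolated)
32 | (4R,5R)-4-{(1S,3R,4R,6S)-6,8-bis[(tert-butyldimethylsilyl)oxy]-3,4-epoxy-1-hydroxy-3-methyl-7-methylideneoctyl}-5-ethenyl-3-methylideneoxolan-2-one | C=C[C@H]1OC(=O)C(=C)[C@@H]1[C@@H](O)C[C@@]2(C)O[C@@H]2C[C@H](O[Si](C)(C)C(C)(C)C)C(=C)CO[Si](C)(C)C(C)(C)C | intermediate
33 | angelic acid, (2Z)-2-methylbut-2-enoic acid | C/C=C(/C)C(=O)O | starting material
34 | (1R,3R,4R,6S)-6,8-bis[(tert-butyldimethylsilyl)oxy]-1-[(2R,3R)-2-ethenyl-4-methylidene-5-oxooxolan-3-yl]-3,4-epoxy-3-methyl-7-methylideneoctyl (2Z)-2-methylbut-2-enoate | C=C[C@H]1OC(=O)C(=C)[C@@H]1[C@H](OC(=O)/C(C)=C\C)C[C@@]2(C)O[C@@H]2C[C@H](O[Si](C)(C)C(C)(C)C)C(=C)CO[Si](C)(C)C(C)(C)C | intermediate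
35 | 3,15-bis-O-(tert-butyldimethylsilyl) ether of the target | C=C1C(=O)O[C@@H]2/C=C(/CO[Si](C)(C)C(C)(C)C)[C@@H](O[Si](C)(C)C(C)(C)C)C[C@H]3O[C@]3(C)C[C@@H](OC(=O)/C(C)=C\C)[C@@H]12 | intermediate
36 | (1R,3S,4Z,6R,7R,8R,10R)-8-angeloyloxy-1,10-epoxy-3,15-dihydroxygermacra-4,11(13)-dien-12,6-olide | C=C1C(=O)O[C@@H]2/C=C(/CO)[C@@H](O)C[C@H]3O[C@]3(C)C[C@@H](OC(=O)/C(C)=C\C)[C@@H]12 | target

## Step count and least certain steps

Total: 23 steps. Longest linear sequence: 17 steps (from 3 through steps 2–14 and 20–23).

**Step 6 (key step).** Most likely failure: transfer of methyl or butyl instead of the alkenyl group from the mixed alanate, incomplete opening of 8, or chelation-driven erosion of alkene geometry if the carboalumination is slow. The fallback sets out from 2 and returns at 12. The alane 10 is quenched with iodine to give 1-({[(3E)-4-iodo-3-methylbut-3-en-1-yl]oxy}methyl)-4-methoxybenzene F1. Iodine–lithium exchange with tert-butyllithium at −78 °C gives [(1E)-4-(4-methoxybenzyloxy)-2-methylbut-1-en-1-yl]lithium F2. F2 opens 8 at the terminal carbon in the presence of BF3·OEt2 at −78 °C to give 12. The bonds formed are the same; only the metal that carries the alkenyl group changes.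

**Step 22.** Most likely failure: cyclisation onto the shielded C4 methylene is slower than intermolecular metathesis at the C5 vinyl group, which would lead to oligomers; closure with the E ring alkene is the second risk. The fallback sets out from 34 and returns at 36. HF·pyridine first removes both silyl ethers to give the 3,15-diol of 34, F5. Its C4 methylene is far less hindered and carries free allylic hydroxyls, which are known to assist ruthenium carbenes. Ring-closing metathesis of F5 under high dilution then gives 36 directly, so the substrate and the order of events change, not only the catalyst.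

**Step 21.** Most likely failure: the alkoxyphosphonium ion at C8 eliminates towards C7, or is intercepted by the lactone carbonyl, faster than the weakly acidic angelic acid displaces it; partial Z to E isomerisation of the ester by the phosphine is a lesser risk. The fallback sets out from 32 and returns at 34 and decouples inversion from acylation. A Mitsunobu reaction with the much stronger chloroacetic acid gives the inverted (8R)-chloroacetate of 32, F4. Thiourea and NaHCO3 in ethanol remove the chloroacetyl group to give the (8R)-alcohol epimer of 32, F3. F3 is esterified with retention by the Yamaguchi method (33, 2,4,6-trichlorobenzoyl chloride, Et3N, toluene, 75 °C) to give 34.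

**Step 20.** Most likely failure: loss or reversal of simple diastereoselection at C8 (chair versus boat-like addition on zinc in water), or opening of the β,γ-epoxy aldehyde before C–C bond formation. The fallback sets out from 20 and 30 and returns at 34; it makes the route independent of the sense of addition. The C8 epimers are separated. 32 continues through step 21 (inversion). The (8R)-alcohol epimer of 32, F3, is esterified with retention by the Yamaguchi method (33, 2,4,6-trichlorobenzoyl chloride, Et3N, toluene, 75 °C) to give the same 34.

## Further compounds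

F1 | step 6 | 1-({[(3E)-4-iodo-3-methylbut-3-en-1-yl]oxy}methyl)-4-methoxybenzene | COc1ccc(COCC/C(C)=C/I)cc1
F2 | step 6 | [(1E)-4-(4-methoxybenzyloxy)-2-methylbut-1-en-1-yl]lithium | COc1ccc(COCC/C(C)=C/[Li])cc1
F3 | step 20 | (8R)-alcohol epimer of 32: (4R,5R)-4-{(1R,3R,4R,6S)-6,8-bis[(tert-butyldimethylsilyl)oxy]-3,4-epoxy-1-hydroxy-3-methyl-7-methylideneoctyl}-5-ethenyl-3-methylideneoxolan-2-one | C=C[C@H]1OC(=O)C(=C)[C@@H]1[C@H](O)C[C@@]2(C)O[C@@H]2C[C@H](O[Si](C)(C)C(C)(C)C)C(=C)CO[Si](C)(C)C(C)(C)C
F4 | step 21 | (8R)-chloroacetate: chloroacetic ester of F3 | C=C[C@H]1OC(=O)C(=C)[C@@H]1[C@H](OC(=O)CCl)C[C@@]2(C)O[C@@H]2C[C@H](O[Si](C)(C)C(C)(C)C)C(=C)CO[Si](C)(C)C(C)(C)C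
F5 | step 22 | 3,15-diol of 34 (both silyl ethers removed) | C=C[C@H]1OC(=O)C(=C)[C@@H]1[C@H](OC(=O)/C(C)=C\C)C[C@@]2(C)O[C@@H]2C[C@H](O)C(=C)CO
A1 | alternative 1 | ten-membered 8-angeloyloxy-3,15-dihydroxy-1(10)E,4Z,11(13)-trien-12-oic acid (C6 unoxidised) | C=C(C(=O)O)[C@H]1C/C=C(/CO)[C@@H](O)C/C=C(\C)C[C@H]1OC(=O)/C(C)=C\C
A2 | alternative 1 | 1(10)-ene (desepoxy) form of the target | C=C1C(=O)O[C@@H]2/C=C(/CO)[C@@H](O)C/C=C(\C)C[C@@H](OC(=O)/C(C)=C\C)[C@@H]12
A3 | alternative 2 | cis-fused five–seven bicyclic carbinol mesylate (C6–C10 bond, tertiary C6 alcohol, C1 mesylate, C10 methyl, C3 and C15 silyl ethers, C8 p-methoxybenzyl ether, C7 2,2-dimethoxyethyl) | O[C@@]12/C=C(/CO[Si](C)(C)C(C)(C)C)[C@@H](O[Si](C)(C)C(C)(C)C)C[C@@H](OS(C)(=O)=O)[C@]1(C)C[C@@H](OCc1ccc(OC)cc1)[C@H]2CC(OC)OC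
A4 | alternative 2 | ten-membered 1(10)E,4Z-dien-6-one carrying C7 and C8 | O=C1/C=C(/CO[Si](C)(C)C(C)(C)C)[C@@H](O[Si](C)(C)C(C)(C)C)C/C=C(\C)C[C@@H](OCc2ccc(OC)cc2)[C@H]1CC(OC)OC
A5 | alternative 3 | 2-[(2E)-5-(4-methoxybenzyloxy)-2-methylpent-2-en-1-yl]-1,3-dithiane | COc1ccc(COCC/C=C(\C)CC2SCCCS2)cc1
A6 | alternative 3 | (5S)-5-{[(tert-butyldimethylsilyl)oxy]methyl}furan-2(5H)-one | O=C1C=C[C@@H](CO[Si](C)(C)C(C)(C)C)O1
A7 | alternative 3 | N,N-dimethylmethyleneiminium iodide | C=[N+](C)C.[I-]
A8 | alternative 3 | trans-disubstituted lactone Mannich base with C8 as dithiane | CN(C)CC1C(=O)O[C@H](CO[Si](C)(C)C(C)(C)C)[C@H]1C2(C/C(C)=C/CCOCc3ccc(OC)cc3)SCCCS2
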